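**Retrosynthetic overview**

1. Target 24 ⇐ dimethoxyquinone 23 ⇐ tetramethoxyarene 22. The quinone ring is never built: it is unmasked from commercial 1,2,4,5-tetramethoxybenzene (cerium oxidation, then hydrolysis of the methoxy group next to the alkyl chain).
2. Cyclohexene ring (C1 = stereogenic CH, C2 = methyl-bearing sp2 carbon, C3 = ring =CH, C4 and C5 = CH2, C6 = CMe2): one of the two methyl groups on C6 is read as a carboxyl carbon, so 22 ⇐ acid 17.
3. Enabling feature: the C1–C6 bond joins the stereogenic CH to the quaternary carbon and is allylic to C2=C3, so O=C–C6–C1–C2=C3 is a Claisen retron. C3 and C6 are bridged by the ring methylenes C4–C5, so the allylic oxygen on C3 and the acyl carbon fit into one six-membered lactone: 17 ⇐ δ-lactone 14 by a lactone-to-carbocycle Ireland–Claisen rearrangement (C3–O broken, C1–C6 made, chirality passed from C3 to C1).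
4. Lactone 14 ⇐ enal 6 + ester-bearing mixed diorganozinc 12 (catalytic asymmetric addition sets C3–O); 6 ⇐ geranylarene 4 (allylic oxidation of the E methyl group) ⇐ lithiated 1 + geranyl bromide 2.
5. Order of rings: arene bought; temporary lactone ring (step 6); cyclohexene ring, the only ring of the skeleton that is closed and the last ring made (step 7).

Key step: step 7

Remark: the ring-atom numbering C1–C6 of line 2 is used throughout. The ring CH carries the descriptor R in 16–21 and S in 22–24 without any change in space, because the CIP rank of C6 drops when its oxygenated carbon becomes a methyl group.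

Assumption: compounds 7–14 are carried as mixtures at the methyl-bearing α-carbon (left unspecified in the SMILES), since this carbon becomes sp2 in step 7. The facial sense of step 6 is assigned by analogy with aryl and alkenyl aldehydes and would be checked on 14 before it is carried on.

**Step 1**
Reactants: 1 1,2,4,5-tetramethoxybenzene; 2 geranyl bromide [(2E)-1-bromo-3,7-dimethylocta-2,6-diene]
Product: 4 3-[(2E)-3,7-dimethylocta-2,6-dien-1-yl]-1,2,4,5-tetramethoxybenzene, via aryllithium 3 (not isolated)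
Conditions: n-BuLi (1.1 equiv), TMEDA, THF, 0 °C; CuI (10 mol %), then 2, −40 °C → rt
Reagents that add atoms: none
Why: Ortho-lithiation between two methoxy groups gives aryllithium 3, which after transmetalation to copper should alkylate the primary allylic bromide at its α-carbon (copper-catalysed aryl–allyl coupling, SN2) with the E geometry kept.

**Step 2**
Reactants: 4 3-[(2E)-3,7-dimethylocta-2,6-dien-1-yl]-1,2,4,5-tetramethoxybenzene
Product: 5 (2E,6E)-2,6-dimethyl-8-(2,3,5,6-tetramethoxyphenyl)octa-2,6-dien-1-ol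
Conditions: SeO2 (0.3 equiv), t-BuOOH (70% aq., 3 equiv), salicylic acid (10 mol %), CH2Cl2, 0 °C → rt
Reagents that add atoms: tert-butyl hydroperoxide CC(C)(C)OO (oxygen atom, relayed by selenium dioxide O=[Se]=O)
Why: SeO2-catalysed allylic oxidation (Riley oxidation; ene reaction then [2,3]-sigmatropic shift) should take the terminal, more accessible trisubstituted alkene at its (E)-methyl group and so fix the 2E geometry; any enal 6 formed by over-oxidation is carried along.

**Step 3**
Reactants: 5 (2E,6E)-2,6-dimethyl-8-(2,3,5,6-tetramethoxyphenyl)octa-2,6-dien-1-ol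
Product: 6 (2E,6E)-2,6-dimethyl-8-(2,3,5,6-tetramethoxyphenyl)octa-2,6-dienal
Conditions: MnO2 (activated, 15 equiv), CH2Cl2, rt
Reagents that add atoms: none
Why: MnO2 oxidises allylic alcohols selectively to enals without E/Z isomerisation (allylic alcohol oxidation).

**Step 4**
Reactants: 7 α-methyl-γ-butyrolactone (racemic 3-methyloxolan-2-one)
Product: 9 ethyl 4-iodo-2-methylbutanoate, via trimethylsilyl ester 8 (not isolated)
Conditions: Me3SiI (1.2 equiv), CH2Cl2, rt → 40 °C; then EtOH (excess), 0 °C → rt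
Reagents that add atoms: iodotrimethylsilane C[Si](C)(C)I; ethanol CCO
Why: Iodotrimethylsilane silylates the lactone carbonyl and iodide opens the ring by SN2 attack at the O–CH2 carbon, and ethanolysis of silyl ester 8 under the acid formed gives the ethyl ester (lactone opening to an ω-iodo ester).

**Step 5**
Reactants: 9 ethyl 4-iodo-2-methylbutanoate
Product: 12 (4-ethoxy-3-methyl-4-oxobutyl)[(trimethylsilyl)methyl]zinc, via ethyl(alkyl)zinc 10 (not isolated), via dialkylzinc 11 (not isolated)
Conditions: Et2Zn (5 equiv, neat), CuI (0.3 mol %), 50 °C; iodoethane and excess Et2Zn removed at 50 °C under vacuum (two molecules of 10 giving one of 11); then (Me3SiCH2)2Zn (0.5 equiv relative to 9, one per dialkylzinc 11), Et2O, rt; solution used at once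
Reagents that add atoms: diethylzinc CC[Zn]CC; bis[(trimethylsilyl)methyl]zinc C[Si](C)(C)C[Zn]C[Si](C)(C)C
Why: Copper-catalysed iodine–zinc exchange converts the primary iodide into ethyl(alkyl)zinc 10 with the ester untouched, removal of iodoethane and diethylzinc under vacuum drives it to the salt-free dialkylzinc 11, and ligand redistribution with bis[(trimethylsilyl)methyl]zinc then gives the mixed diorganozinc 12, in which the trimethylsilylmethyl group is a non-transferable ligand so that every molecule carries one transferable ester-bearing alkyl group (preparation of functionalised mixed diorganozincs).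

**Step 6**
Reactants: 6 (2E,6E)-2,6-dimethyl-8-(2,3,5,6-tetramethoxyphenyl)octa-2,6-dienal; 12 (4-ethoxy-3-methyl-4-oxobutyl)[(trimethylsilyl)methyl]zinc
Product: 14 (6R)-3-methyl-6-[(2E,6E)-6-methyl-8-(2,3,5,6-tetramethoxyphenyl)octa-2,6-dien-2-yl]oxan-2-one (mixture of C3 epimers), via δ-hydroxy ester 13 (not isolated)
Conditions: 12 (1.6 equiv), Ti(OiPr)4 (2 equiv), (1S,2S)-N,N'-bis(trifluoromethanesulfonyl)cyclohexane-1,2-diamine (8 mol %), Et2O/toluene, −20 °C; 1 M HCl work-up; then pyridinium p-toluenesulfonate (5 mol %), toluene, 45 °C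
Reagents that add atoms: none
Why: Titanium/bis(sulfonamide)-catalysed enantioselective addition of a functionalised mixed diorganozinc to an α-branched enal, in which only the ester-bearing alkyl group of 12 is transferred and the (1S,2S)-ligand is expected to deliver it to the Re face and so set the (R)-carbinol carbon (ring atom C3), after which δ-hydroxy ester 13 closes to the δ-lactone under mild acid.

**Step 7**
Reactants: 14 (6R)-3-methyl-6-[(2E,6E)-6-methyl-8-(2,3,5,6-tetramethoxyphenyl)octa-2,6-dien-2-yl]oxan-2-one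
Product: 17 (1S,2R)-1,3-dimethyl-2-[(3E)-3-methyl-5-(2,3,5,6-tetramethoxyphenyl)pent-3-en-1-yl]cyclohex-3-ene-1-carboxylic acid, via silyl ketene acetal 15 (not isolated), via trimethylsilyl ester 16 (not isolated)
Conditions: lithium diisopropylamide (1.3 equiv), Me3SiCl/Et3N (premixed, 3 equiv each), THF, −78 °C → rt; solvent change to toluene, 110 °C; then 1 M HCl, THF, rt
Reagents that add atoms: none
Why: Ireland–Claisen rearrangement of a lactone enolate: internal silylation gives the cyclic silyl ketene acetal 15, whose C6=C(OSi)–O–C3–C2=C1 array undergoes a suprafacial [3,3]-sigmatropic shift that breaks the allylic C3–O bond, forms the C1–C6 bond and moves the double bond to C2=C3, the silyl ester 16 being hydrolysed on work-up. The closest known reaction type is the Ireland–Claisen rearrangement of ω-alkenyl lactone silyl ketene acetals to cycloalkenecarboxylic acids and of 6-alkenyl-1,4-dioxan-2-ones to dihydropyran-2-carboxylic acids, which pass through the same bridged boat transition state. The cyclohexene ring is closed by this six-centre pericyclic shift itself (six-membered lactone to six-membered carbocycle), the C4–C5 bridge holding the ketene acetal under one face of the alkene only. The new stereocentre C1 is controlled by the (R)-configured C3–O carbon together with the E geometry of the C1=C2 bond (1,3-chirality transfer, C3 becoming sp2), which should give the S configuration required at C1 of the target; the quaternary centre C6 is set at the same time by the ring-fixed ketene acetal geometry (carboxyl cis to the side chain) and loses its stereogenicity in step 10. The step needs O- and not C-silylation (Me3SiCl/Et3N internal quench of the tetrasubstituted enolate), complete chirality transfer (secured by the bridged transition state and the geometrically pure alkene from step 2) and the α-position of the ring double bond (fixed by the mechanism, so that no β- or γ-isomer can arise).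

**Step 8**
Reactants: 17 (1S,2R)-1,3-dimethyl-2-[(3E)-3-methyl-5-(2,3,5,6-tetramethoxyphenyl)pent-3-en-1-yl]cyclohex-3-ene-1-carboxylic acid
Product: 18 {(1S,2R)-1,3-dimethyl-2-[(3E)-3-methyl-5-(2,3,5,6-tetramethoxyphenyl)pent-3-en-1-yl]cyclohex-3-en-1-yl}methanol
Conditions: LiAlH4 (3 equiv), THF, 0 °C → 65 °C
Reagents that add atoms: none
Why: LiAlH4 reduces the hindered α-quaternary carboxylic acid to the neopentyl-type alcohol without touching alkenes or stereocentres (hydride reduction).

**Step 9**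
Reactants: 18 {(1S,2R)-1,3-dimethyl-2-[(3E)-3-methyl-5-(2,3,5,6-tetramethoxyphenyl)pent-3-en-1-yl]cyclohex-3-en-1-yl}methanol
Product: 19 (1S,2R)-1,3-dimethyl-2-[(3E)-3-methyl-5-(2,3,5,6-tetramethoxyphenyl)pent-3-en-1-yl]cyclohex-3-ene-1-carbaldehyde
Conditions: Dess–Martin periodinane (1.3 equiv), CH2Cl2, 0 °C → rt
Reagents that add atoms: none
Why: Dess–Martin oxidation should give the non-enolisable aldehyde under neutral conditions.

**Step 10**
Reactants: 19 (1S,2R)-1,3-dimethyl-2-[(3E)-3-methyl-5-(2,3,5,6-tetramethoxyphenyl)pent-3-en-1-yl]cyclohex-3-ene-1-carbaldehyde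
Product: 22 3-[(2E)-3-methyl-5-[(1S)-2,6,6-trimethylcyclohex-2-en-1-yl]pent-2-en-1-yl]-1,2,4,5-tetramethoxybenzene, via tosylhydrazone 20 (not isolated), via alkyldiazene 21 (not isolated)
Conditions: TsNHNH2 (1.2 equiv), EtOH, 50 °C; then catecholborane (3 equiv), CHCl3, 0 °C → rt; NaOAc·3H2O (5 equiv), 60 °C
Reagents that add atoms: none
Why: Caglioti-type deoxygenation, in which tosylhydrazone 20 is reduced at its C=N carbon by catecholborane and acetate then releases sulfinate to give diazene 21, which loses N2 to leave the methyl group, so that C6 becomes the non-stereogenic gem-dimethyl carbon under conditions too weakly basic to move the benzylic–allylic double bond.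

**Step 11**
Reactants: 22 3-[(2E)-3-methyl-5-[(1S)-2,6,6-trimethylcyclohex-2-en-1-yl]pent-2-en-1-yl]-1,2,4,5-tetramethoxybenzene
Product: 23 2,5-dimethoxy-3-[(2E)-3-methyl-5-[(1S)-2,6,6-trimethylcyclohex-2-en-1-yl]pent-2-en-1-yl]cyclohexa-2,5-diene-1,4-dione
Conditions: (NH4)2Ce(NO3)6 (2.5 equiv), MeCN/H2O (2:1), 0 °C
Reagents that add atoms: water O
Why: Oxidative demethylation of a para-dimethoxyarene by tetravalent cerium; either para pair gives the same 2,5-dimethoxyquinone, and the isolated trisubstituted alkenes are expected to survive at 0 °C.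

**Step 12**
Reactants: 23 2,5-dimethoxy-3-[(2E)-3-methyl-5-[(1S)-2,6,6-trimethylcyclohex-2-en-1-yl]pent-2-en-1-yl]cyclohexa-2,5-diene-1,4-dione
Product: 24 2-hydroxy-5-methoxy-3-[(2E)-3-methyl-5-[(1S)-2,6,6-trimethylcyclohex-2-en-1-yl]pent-2-en-1-yl]cyclohexa-2,5-diene-1,4-dione (CNP0018448.1)
Conditions: HClO4 (60% aq.), THF, 0 °C → rt
Reagents that add atoms: water O
Why: Acid hydrolysis of a vinylogous ester (water adds to the protonated enone, methanol leaves); the methoxy group flanked by the alkyl chain and a carbonyl group is twisted out of conjugation and is the one expected to be cleaved, as is usual for 3-alkyl-2,5-dimethoxy-1,4-benzoquinones, while the conjugated 5-methoxy group stays.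

**Compound list**

1 | 1,2,4,5-tetramethoxybenzene | COc1cc(OC)c(OC)cc1OC | starting material
2 | geranyl bromide, (2E)-1-bromo-3,7-dimethylocta-2,6-diene | CC(C)=CCC/C(C)=C/CBr | starting material
3 | (2,3,5,6-tetramethoxyphenyl)lithium | [Li]c1c(OC)c(OC)cc(OC)c1OC | intermediate
4 | 3-[(2E)-3,7-dimethylocta-2,6-dien-1-yl]-1,2,4,5-tetramethoxybenzene | COc1cc(OC)c(OC)c(C/C=C(\C)CCC=C(C)C)c1OC | intermediate
5 | (2E,6E)-2,6-dimethyl-8-(2,3,5,6-tetramethoxyphenyl)octa-2,6-dien-1-ol | COc1cc(OC)c(OC)c(C/C=C(\C)CC/C=C(\C)CO)c1OC | intermediate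
6 | (2E,6E)-2,6-dimethyl-8-(2,3,5,6-tetramethoxyphenyl)octa-2,6-dienal | COc1cc(OC)c(OC)c(C/C=C(\C)CC/C=C(\C)C=O)c1OC | intermediate
7 | α-methyl-γ-butyrolactone (racemic 3-methyloxolan-2-one) | CC1CCOC1=O | starting material
8 | trimethylsilyl 4-iodo-2-methylbutanoate | CC(CCI)C(=O)O[Si](C)(C)C | intermediate
9 | ethyl 4-iodo-2-methylbutanoate (racemic) | CCOC(=O)C(C)CCI | intermediate
10 | ethyl(4-ethoxy-3-methyl-4-oxobutyl)zinc | CCOC(=O)C(C)CC[Zn]CC | intermediate
11 | bis(4-ethoxy-3-methyl-4-oxobutyl)zinc | CCOC(=O)C(C)CC[Zn]CCC(C)C(=O)OCC | intermediate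
12 | (4-ethoxy-3-methyl-4-oxobutyl)[(trimethylsilyl)methyl]zinc | CCOC(=O)C(C)CC[Zn]C[Si](C)(C)C | intermediate
13 | ethyl (5R,6E,10E)-5-hydroxy-2,6,10-trimethyl-12-(2,3,5,6-tetramethoxyphenyl)dodeca-6,10-dienoate (C2 epimers) | CCOC(=O)C(C)CC[C@@H](O)/C(C)=C/CC/C(C)=C/Cc1c(OC)c(OC)cc(OC)c1OC | intermediate
14 | (6R)-3-methyl-6-[(2E,6E)-6-methyl-8-(2,3,5,6-tetramethoxyphenyl)octa-2,6-dien-2-yl]oxan-2-one (C3 epimers) | O=C1O[C@H](CCC1C)/C(C)=C/CC/C(C)=C/Cc2c(OC)c(OC)cc(OC)c2OC | intermediate
15 | trimethyl({(2R)-5-methyl-2-[(2E,6E)-6-methyl-8-(2,3,5,6-tetramethoxyphenyl)octa-2,6-dien-2-yl]-3,4-dihydro-2H-pyran-6-yl}oxy)silane | CC1=C(O[Si](C)(C)C)O[C@H](CC1)/C(C)=C/CC/C(C)=C/Cc2c(OC)c(OC)cc(OC)c2OC | intermediate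
16 | trimethylsilyl (1S,2R)-1,3-dimethyl-2-[(3E)-3-methyl-5-(2,3,5,6-tetramethoxyphenyl)pent-3-en-1-yl]cyclohex-3-ene-1-carboxylate | COc1cc(OC)c(OC)c(C/C=C(\C)CC[C@@H]2C(C)=CCC[C@]2(C)C(=O)O[Si](C)(C)C)c1OC | intermediate
17 | (1S,2R)-1,3-dimethyl-2-[(3E)-3-methyl-5-(2,3,5,6-tetramethoxyphenyl)pent-3-en-1-yl]cyclohex-3-ene-1-carboxylic acid | COc1cc(OC)c(OC)c(C/C=C(\C)CC[C@@H]2C(C)=CCC[C@]2(C)C(O)=O)c1OC | intermediate
18 | {(1S,2R)-1,3-dimethyl-2-[(3E)-3-methyl-5-(2,3,5,6-tetramethoxyphenyl)pent-3-en-1-yl]cyclohex-3-en-1-yl}methanol | COc1cc(OC)c(OC)c(C/C=C(\C)CC[C@@H]2C(C)=CCC[C@]2(C)CO)c1OC | intermediate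
19 | (1S,2R)-1,3-dimethyl-2-[(3E)-3-methyl-5-(2,3,5,6-tetramethoxyphenyl)pent-3-en-1-yl]cyclohex-3-ene-1-carbaldehyde | COc1cc(OC)c(OC)c(C/C=C(\C)CC[C@@H]2C(C)=CCC[C@]2(C)C=O)c1OC | intermediate
20 | N'-({(1S,2R)-1,3-dimethyl-2-[(3E)-3-methyl-5-(2,3,5,6-tetramethoxyphenyl)pent-3-en-1-yl]cyclohex-3-en-1-yl}methylidene)-4-methylbenzenesulfonohydrazide | COc1cc(OC)c(OC)c(C/C=C(\C)CC[C@@H]2C(C)=CCC[C@]2(C)C=NNS(=O)(=O)c3ccc(C)cc3)c1OC | intermediate
21 | ({(1S,2R)-1,3-dimethyl-2-[(3E)-3-methyl-5-(2,3,5,6-tetramethoxyphenyl)pent-3-en-1-yl]cyclohex-3-en-1-yl}methyl)diazene | COc1cc(OC)c(OC)c(C/C=C(\C)CC[C@@H]2C(C)=CCC[C@]2(C)CN=N)c1OC | intermediate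
22 | 3-[(2E)-3-methyl-5-[(1S)-2,6,6-trimethylcyclohex-2-en-1-yl]pent-2-en-1-yl]-1,2,4,5-tetramethoxybenzene | COc1cc(OC)c(OC)c(C/C=C(\C)CC[C@@H]2C(C)=CCCC2(C)C)c1OC | intermediate
23 | 2,5-dimethoxy-3-[(2E)-3-methyl-5-[(1S)-2,6,6-trimethylcyclohex-2-en-1-yl]pent-2-en-1-yl]cyclohexa-2,5-diene-1,4-dione | COC1=CC(=O)C(OC)=C(C/C=C(\C)CC[C@@H]2C(C)=CCCC2(C)C)C1=O | intermediate
24 | 2-hydroxy-5-methoxy-3-[(2E)-3-methyl-5-[(1S)-2,6,6-trimethylcyclohex-2-en-1-yl]pent-2-en-1-yl]cyclohexa-2,5-diene-1,4-dione | COC1=CC(=O)C(O)=C(C/C=C(\C)CC[C@@H]2C(C)=CCCC2(C)C)C1=O | target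

**Step count and risks**

Total step count: 12. Longest linear sequence: 10 steps (steps 1–3 and 6–12); steps 4 and 5 prepare the zinc reagent.

Steps most likely to fail:

- **Step 7.** The sigmatropic shift must join a tetrasubstituted ketene acetal carbon to a trisubstituted alkene terminus, and may be outrun by C-silylation of the enolate or by loss of the silyl group on heating. Fallback, from 14 back to 19: lactone 14 would be reduced (i-Bu2AlH, CH2Cl2, −78 °C) to the lactol (6R)-3-methyl-6-[(2E,6E)-6-methyl-8-(2,3,5,6-tetramethoxyphenyl)octa-2,6-dien-2-yl]oxan-2-ol F1. F1 would be dehydrated through its anomeric mesylate (6R)-3-methyl-6-[(2E,6E)-6-methyl-8-(2,3,5,6-tetramethoxyphenyl)octa-2,6-dien-2-yl]oxan-2-yl methanesulfonate F2 (MsCl, Et3N, CH2Cl2, 0 → 40 °C, not isolated) to the cyclic enol ether (2R)-5-methyl-2-[(2E,6E)-6-methyl-8-(2,3,5,6-tetramethoxyphenyl)octa-2,6-dien-2-yl]-3,4-dihydro-2H-pyran F3. F3 would be heated (toluene, sealed tube, 180–200 °C, trace of Et3N) in a thermal Claisen rearrangement of the allyl vinyl ether through the same bridged boat. This neutral variant carries no silyl group, tolerates the higher temperature and should give aldehyde 19 directly, so steps 8 and 9 fall away.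

- **Step 6.** Alkyl transfer from the ester-bearing zinc reagent may be slow, and uncatalysed background addition or transfer of ethyl groups from incompletely removed diethylzinc may erode the enantiomeric purity. Fallback, from 6 back to 14: enal 6 would be allylated with B-allyldiisopinocampheylborane of the (−)-α-pinene series [from (+)-B-methoxydiisopinocampheylborane and allylmagnesium bromide; Et2O, −78 °C; NaOH/H2O2 work-up] to give (4R,5E,9E)-5,9-dimethyl-11-(2,3,5,6-tetramethoxyphenyl)undeca-1,5,9-trien-4-ol F4. F4 would be acylated (methacryloyl chloride, Et3N, 4-dimethylaminopyridine, CH2Cl2) to (4R,5E,9E)-5,9-dimethyl-11-(2,3,5,6-tetramethoxyphenyl)undeca-1,5,9-trien-4-yl 2-methylprop-2-enoate F5. Ring-closing metathesis [second-generation Grubbs catalyst (H2IMes)(PCy3)Cl2Ru=CHPh, CH2Cl2, 40 °C] would give (6R)-3-methyl-6-[(2E,6E)-6-methyl-8-(2,3,5,6-tetramethoxyphenyl)octa-2,6-dien-2-yl]-5,6-dihydro-2H-pyran-2-one F6. Conjugate reduction ([(Ph3P)CuH]6 cat., polymethylhydrosiloxane, toluene) would then give lactone 14.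

- **Step 12.** Water may add at the unhindered vinylogous ester (loss of regiocontrol), or the new hydroxyl may add to the side-chain double bond under the acid. Fallback, from 23 back to 24: 23 would be hydrolysed completely (NaOH, MeOH/H2O, 40 °C, then acidification) to 2,5-dihydroxy-3-[(2E)-3-methyl-5-[(1S)-2,6,6-trimethylcyclohex-2-en-1-yl]pent-2-en-1-yl]cyclohexa-2,5-diene-1,4-dione F7. F7 would be etherified once under equilibrating Fischer-type conditions (MeOH, HC(OMe)3, pyridinium p-toluenesulfonate cat., 25 °C). The hydroxyl flanked by the ring hydrogen should be methylated and the hindered, hydrogen-bonded hydroxyl next to the alkyl chain kept, which gives target 24.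

**Further compounds**

F1 | step 7 | (6R)-3-methyl-6-[(2E,6E)-6-methyl-8-(2,3,5,6-tetramethoxyphenyl)octa-2,6-dien-2-yl]oxan-2-ol (mixture at C2 and C3) | OC1O[C@H](CCC1C)/C(C)=C/CC/C(C)=C/Cc2c(OC)c(OC)cc(OC)c2OC
F2 | step 7 | (6R)-3-methyl-6-[(2E,6E)-6-methyl-8-(2,3,5,6-tetramethoxyphenyl)octa-2,6-dien-2-yl]oxan-2-yl methanesulfonate | CS(=O)(=O)OC1O[C@H](CCC1C)/C(C)=C/CC/C(C)=C/Cc2c(OC)c(OC)cc(OC)c2OC
F3 | step 7 | (2R)-5-methyl-2-[(2E,6E)-6-methyl-8-(2,3,5,6-tetramethoxyphenyl)octa-2,6-dien-2-yl]-3,4-dihydro-2H-pyran | CC1=CO[C@H](CC1)/C(C)=C/CC/C(C)=C/Cc2c(OC)c(OC)cc(OC)c2OC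
F4 | step 6 | (4R,5E,9E)-5,9-dimethyl-11-(2,3,5,6-tetramethoxyphenyl)undeca-1,5,9-trien-4-ol | O[C@H](CC=C)/C(C)=C/CC/C(C)=C/Cc1c(OC)c(OC)cc(OC)c1OC
F5 | step 6 | (4R,5E,9E)-5,9-dimethyl-11-(2,3,5,6-tetramethoxyphenyl)undeca-1,5,9-trien-4-yl 2-methylprop-2-enoate | CC(=C)C(=O)O[C@H](CC=C)/C(C)=C/CC/C(C)=C/Cc1c(OC)c(OC)cc(OC)c1OC
F6 | step 6 | (6R)-3-methyl-6-[(2E,6E)-6-methyl-8-(2,3,5,6-tetramethoxyphenyl)octa-2,6-dien-2-yl]-5,6-dihydro-2H-pyran-2-one | O=C1O[C@H](CC=C1C)/C(C)=C/CC/C(C)=C/Cc2c(OC)c(OC)cc(OC)c2OC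
F7 | step 12 | 2,5-dihydroxy-3-[(2E)-3-methyl-5-[(1S)-2,6,6-trimethylcyclohex-2-en-1-yl]pent-2-en-1-yl]cyclohexa-2,5-diene-1,4-dione | OC1=CC(=O)C(O)=C(C/C=C(\C)CC[C@@H]2C(C)=CCCC2(C)C)C1=O
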